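The key step exploits the unsubstituted C5=C6 edge of the quinone ring, flanked by carbonyl carbons C4 and C1: it is the image of acetylene. Cutting C4–C5 and C6–C1 leaves C1, C2 (nonadecyl), C3 and C4 as a maleoyl unit. The precursor is a cobaltacyclopentenedione, made by insertion of monovalent cobalt into the CO–CO bond of 3-nonadecylcyclobutenedione. It takes up acetylene and closes the quinone ring in one operation, at the final oxidation level. The symmetric alkyne removes any regiochemical question. The cyclobutenedione comes from diisopropyl squarate by two 1,2-additions (Grignard, hydride) and acidic transposition.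

Key step: step 4

Remark: the side chain is read as an unbranched nonadecyl group (19 carbons). The target has no stereocentre. The transient stereocentres of the cyclobutene intermediates are racemic or unassigned and are erased before the key step.

Step 1
Reactants: 1 1-bromononadecane; 2 diisopropyl squarate (3,4-diisopropoxycyclobut-3-ene-1,2-dione)
Product: 4 racemic 4-hydroxy-2,3-diisopropoxy-4-nonadecylcyclobut-2-en-1-one, via nonadecylmagnesium bromide 3 (not isolated)
Conditions: 1, Mg turnings, THF, reflux; then added to 2, THF, −78 → −20 °C; sat. aq. NH4Cl
Reagents that add atoms: magnesium, [Mg] (held in 3 only)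
Why: Grignard 1,2-addition to one of the two equivalent carbonyl groups of the squarate leaves an alkoxide whose remaining carbonyl is only a vinylogous ester, so the addition should stop after one equivalent; the new stereocentre is racemic and is erased in step 2.

Step 2
Reactants: 4 racemic 4-hydroxy-2,3-diisopropoxy-4-nonadecylcyclobut-2-en-1-one
Product: 6 3-nonadecylcyclobut-3-ene-1,2-dione, via cyclobutenediol 5 (not isolated)
Conditions: LiAlH4, THF, −40 → 0 °C; then aq. HCl (2 mol/L), THF–CH2Cl2, rt
Reagents that add atoms: water, O
Why: 1,2-reduction of the vinylogous ester carbonyl is followed by two acid-induced allylic ionisations, each giving an isopropoxy-stabilised cation that is hydrolysed to a carbonyl group (a double Stork–Danheiser-type transposition); this places both C=O groups on the former enol ether carbons, leaves the C(nonadecyl)=CH double bond and erases both stereocentres of 5.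

Step 3
Reactants: 6 3-nonadecylcyclobut-3-ene-1,2-dione
Product: 8 chloro(dimethylglyoxime)(pyridine)(2-nonadecylmaleoyl)cobalt, via bis(triphenylphosphine)maleoylcobalt chloride 7 (not isolated)
Conditions: ClCo(PPh3)3, PhH, rt, Ar; then dimethylglyoxime, pyridine, rt; PPh3 removed by chromatography (SiO2)
Reagents that add atoms: chlorotris(triphenylphosphine)cobalt, Cl[Co-3]([P+](c1ccccc1)(c1ccccc1)c1ccccc1)([P+](c1ccccc1)(c1ccccc1)c1ccccc1)[P+](c1ccccc1)(c1ccccc1)c1ccccc1; dimethylglyoxime, CC(=NO)C(C)=NO; pyridine, c1ccncc1
Why: Oxidative insertion of monovalent cobalt into the strained CO–CO bond of a cyclobutenedione (carbon–carbon bond activation) gives the five-membered trivalent-cobalt diacyl, and ligand substitution by chelating dimethylglyoxime and pyridine should expel both phosphines and give an air-stable saturated complex.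

Step 4
Reactants: 8 chloro(dimethylglyoxime)(pyridine)(2-nonadecylmaleoyl)cobalt; 9 acetylene
Product: 10 2-nonadecyl-1,4-benzoquinone
Conditions: HC≡CH (1 atm, acetone-free, slow stream), CoCl2·6H2O, ClCH2CH2Cl, 70–80 °C; work-up in air
Reagents that add atoms: none
Why: The Lewis acid CoCl2·6H2O loosens pyridine (or chloride) from the saturated trivalent-cobalt complex 8, acetylene binds at the freed site and inserts into one cobalt–acyl bond to give a seven-membered cobaltacycloheptadienedione (first new carbon–carbon bond), and reductive elimination of its vinyl and acyl ligands forms the second bond and releases the quinone from monovalent cobalt. The closest known reaction type is the quinone synthesis from maleoylcobalt or phthaloylcobalt complexes and alkynes, formally a metal-mediated [4+2] union of a bisketene equivalent with an alkyne. The one ring closed is the six-membered quinone ring, and it closes by vinyl–acyl reductive elimination with ring contraction of the seven-membered metallacycle, not by a polar or pericyclic cyclisation. No stereocentre is formed. The step needs a single insertion instead of oligomerisation of acetylene, which the single labile site of the chelated complex and the fast ring-closing elimination should secure, and it needs no regiocontrol, since insertion of the symmetric alkyne into either of the two unlike cobalt–acyl bonds leads to the same product. The three unsubstituted CH positions of 10 are open to conjugate addition, which is why the phosphines were exchanged in step 3 before the quinone is released.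

Compound list
1 | 1-bromononadecane | CCCCCCCCCCCCCCCCCCCBr | starting material
2 | diisopropyl squarate (3,4-diisopropoxycyclobut-3-ene-1,2-dione) | CC(C)OC1=C(OC(C)C)C(=O)C1=O | starting material
3 | nonadecylmagnesium bromide | CCCCCCCCCCCCCCCCCCC[Mg]Br | intermediate
4 | racemic 4-hydroxy-2,3-diisopropoxy-4-nonadecylcyclobut-2-en-1-one | CCCCCCCCCCCCCCCCCCCC1(O)C(OC(C)C)=C(OC(C)C)C1=O | intermediate
5 | 3,4-diisopropoxy-1-nonadecylcyclobut-3-ene-1,2-diol (diastereomers, configuration not assigned) | CCCCCCCCCCCCCCCCCCCC1(O)C(O)C(OC(C)C)=C1OC(C)C | intermediate
6 | 3-nonadecylcyclobut-3-ene-1,2-dione | CCCCCCCCCCCCCCCCCCCC1=CC(=O)C1=O | intermediate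
7 | chlorobis(triphenylphosphine)(2-nonadecylmaleoyl)cobalt, five-membered ring Co–C(=O)–C(C19H39)=CH–C(=O) | CCCCCCCCCCCCCCCCCCCC1=CC(=O)[Co-2](Cl)([P+](c2ccccc2)(c2ccccc2)c2ccccc2)([P+](c2ccccc2)(c2ccccc2)c2ccccc2)C1=O | intermediate
8 | chloro(dimethylglyoxime)(pyridine)(2-nonadecylmaleoyl)cobalt, same cobaltacycle with N,N-chelating neutral dimethylglyoxime | CCCCCCCCCCCCCCCCCCCC1=CC(=O)[Co-3]2(Cl)([n+]3ccccc3)([N+](O)=C(C)C(C)=[N+]2O)C1=O | intermediate
9 | acetylene | C#C | starting material
10 | 2-nonadecyl-1,4-benzoquinone (2-nonadecylcyclohexa-2,5-diene-1,4-dione) | CCCCCCCCCCCCCCCCCCCC1=CC(=O)C=CC1=O | target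

Total step count: 4
Longest linear sequence: 4 steps (1 → 4 → 6 → 8 → 10)

Steps most likely to fail

First, step 4. Acetylene may oligomerise at cobalt, and the stationary concentration of the gas in the hot solvent may be too low. The unsubstituted quinone may also be lost by conjugate addition of released pyridine or by reduction through the released low-valent cobalt. The fallback is metal-free and makes the same two bonds one after the other; it sets out from 6. Ethynylmagnesium bromide (THF, −78 °C) should add 1,2 to either carbonyl group. This should give racemic 4-ethynyl-4-hydroxy-3-nonadecylcyclobut-2-en-1-one F1 together with racemic 4-ethynyl-4-hydroxy-2-nonadecylcyclobut-2-en-1-one F2. The unseparated pair is heated in p-xylene (138 °C). There, 4π electrocyclic ring opening with outward rotation of the hydroxy group gives an alkynyl vinylketene, which closes to a six-membered diradical and ends by hydrogen shift from oxygen to carbon (Moore rearrangement). Both adducts converge, and the fallback comes back to the route at 10.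

Second, step 3. Dissociated phosphine may add in conjugate fashion to the unsubstituted ring CH of the dione, the metallacycle may decarbonylate, and the lipophilic complex may separate incompletely from the phosphine. The fallback uses a phosphine-free carbonyl metal in place of cobalt; it sets out from 6. Fe2(CO)9 in benzene (rt to 40 °C) should insert a zerovalent Fe(CO)4 fragment into the CO–CO bond and give tetracarbonyl(2-nonadecylmaleoyl)iron F3, a ferracyclopentenedione. Heating it under acetylene in MeCN (about 90 °C) should lead through the same alkyne insertion and reductive elimination. The fallback comes back to the route at 10 without passing 8.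

Third, step 2. Hydride may be delivered in conjugate fashion with loss of alkoxide, over-reduction may occur, the acid transposition may stop halfway, and the monosubstituted dione may undergo hydration or ring opening in aqueous acid. The fallback builds the four-membered ring by cycloaddition instead of editing a squarate; it sets out from 1. Alkylation of the lithium acetylide–ethylenediamine complex (DMSO, rt) should give henicos-1-yne F4. A [2+2] cycloaddition with dichloroketene (Cl3CCOCl, Zn–Cu couple, Et2O–DME, rt to reflux) joins the ketene carbonyl carbon to the terminal alkyne carbon and should give 4,4-dichloro-3-nonadecylcyclobut-2-en-1-one F5. Hydrolysis of the geminal dichloride (conc. H2SO4, about 50 °C, then ice) comes back to the route at 6 and also bypasses step 1.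

Further compounds
F1 | step 4 | racemic 4-ethynyl-4-hydroxy-3-nonadecylcyclobut-2-en-1-one | CCCCCCCCCCCCCCCCCCCC1=CC(=O)C1(O)C#C
F2 | step 4 | racemic 4-ethynyl-4-hydroxy-2-nonadecylcyclobut-2-en-1-one | CCCCCCCCCCCCCCCCCCCC1=CC(O)(C#C)C1=O
F3 | step 3 | tetracarbonyl(2-nonadecylmaleoyl)iron | CCCCCCCCCCCCCCCCCCCC1=CC(=O)[Fe-4](C#[O+])(C#[O+])(C#[O+])(C#[O+])C1=O
F4 | step 2 | henicos-1-yne | CCCCCCCCCCCCCCCCCCCC#C
F5 | step 2 | 4,4-dichloro-3-nonadecylcyclobut-2-en-1-one | CCCCCCCCCCCCCCCCCCCC1=CC(=O)C1(Cl)Cl
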